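The target is the 3‑O‑[(S)‑2‑methylbutanoyl] ester of (2R,3R)‑pinobanksin. Its pyranone ring carries oxygen on the adjacent carbons C3 (ester) and C4 (ketone), so both C–O bonds are traced back to the C3=C4 alkene of a 2‑phenyl‑2H‑chromene. One syn‑dihydroxylation of (2S)‑5,7‑bis(benzyloxy)‑2‑phenyl‑2H‑chromene, directed to the face remote from the C2 phenyl group, installs O3 trans to phenyl and O4 in a single operation. The chromene comes from 5,7‑dihydroxycoumarin by benzylation, lactol/acetal formation and enantioselective nickel‑catalysed phenylation. Afterwards the electron‑rich benzylic C4 carbinol is oxidised, O3 is acylated and the benzyl ethers are removed.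

Key step: step 5

Remark on descriptors: C2 keeps one spatial arrangement from 6 to 12. It is 2S in chromene 6 and 2R from diol 8 onward only because C3 outranks phenyl once it bears oxygen; likewise C3 is 3S in 8 but 3R in 9, 11 and 12 because the C4 carbonyl then outranks C2.

Assumption: both antipodes of the TADDOL‑derived P‑phenyl phosphonite ligand are accessible (one step from commercial TADDOL), and the antipode that delivers the (2S)‑chromene is used.

Step 1
Reactants: 1 5,7‑dihydroxycoumarin
Product: 2 5,7‑bis(benzyloxy)‑2H‑chromen‑2‑one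
Conditions: BnBr (2.4 equiv), K2CO3 (3 equiv), DMF, 60 °C
Reagents that add atoms: benzyl bromide, BrCc1ccccc1
Why: Williamson ether synthesis: both phenoxides of the coumarin are formed by carbonate and are O‑alkylated by the primary benzylic halide, while the lactone is untouched and no stereocentre is involved.

Step 2
Reactants: 2 5,7‑bis(benzyloxy)‑2H‑chromen‑2‑one
Product: 3 5,7‑bis(benzyloxy)‑2H‑chromen‑2‑ol (racemic lactol)
Conditions: DIBAL‑H (1.2 equiv), CH2Cl2, −78 °C; aq. Rochelle salt
Reagents that add atoms: none
Why: Partial lactone reduction with DIBAL‑H: one hydride is delivered to the lactone carbonyl and the aluminium‑bound tetrahedral intermediate survives at −78 °C until work‑up, so the lactol should form without over‑reduction; its hemiacetal carbon is racemic and is erased in step 4.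

Step 3
Reactants: 3 5,7‑bis(benzyloxy)‑2H‑chromen‑2‑ol
Product: 4 5,7‑bis(benzyloxy)‑2‑ethoxy‑2H‑chromene (racemic acetal)
Conditions: EtOH, PPTS (cat.), rt; Et3N quench
Reagents that add atoms: ethanol, CCO
Why: Acid‑catalysed acetalisation of a lactol: loss of water gives the strongly stabilised 5,7‑dialkoxybenzopyrylium ion, which ethanol in large excess captures at C2; the acetal carbon is racemic and is erased in step 4.

Step 4
Reactants: 4 5,7‑bis(benzyloxy)‑2‑ethoxy‑2H‑chromene; 5 phenylboronic acid
Product: 6 (2S)‑5,7‑bis(benzyloxy)‑2‑phenyl‑2H‑chromene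
Conditions: Ni(cod)2 (5 mol%), TADDOL‑derived P‑phenyl phosphonite (6 mol%), PhB(OH)2 (2 equiv), dioxane, rt, inert atmosphere
Reagents that add atoms: phenylboronic acid, OB(O)c1ccccc1
Why: Nickel‑catalysed enantioselective Suzuki–Miyaura‑type coupling of a chromene acetal with an arylboronic acid: boronic‑acid‑assisted ionisation of the C2–OEt bond and oxidative addition give a planar 2H‑chromenyl (π‑allyl) nickel species from either enantiomer of 4, and after transmetallation the chiral phosphonite ligand controls reductive elimination at C2 (not at the peri‑hindered C4), which sets the single stereocentre as 2S.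

Step 5
Reactants: 6 (2S)‑5,7‑bis(benzyloxy)‑2‑phenyl‑2H‑chromene
Product: 8 (2R,3S,4S)‑5,7‑bis(benzyloxy)‑2‑phenylchroman‑3,4‑diol, via cyclic osmate(VI) ester 7 (not isolated)
Conditions: OsO4 (2–5 mol%), NMO (1.5 equiv), acetone/THF/H2O, 0 °C → rt, dark; aq. Na2SO3
Reagents that add atoms: osmium tetroxide, O=[Os](=O)(=O)=O; N‑methylmorpholine N‑oxide, C[N+]1([O-])CCOCC1; water, O
Why: Osmium tetroxide adds suprafacially across the electron‑rich C3=C4 styrenyl alkene in a concerted [3+2] cycloaddition to give the cyclic osmate ester 7, which water hydrolyses to the cis‑diol while NMO returns osmium to the +8 state (Upjohn dihydroxylation). The closest known reaction is the osmium‑mediated dihydroxylation of flav‑3‑enes, which delivers 2,3‑trans‑3,4‑cis‑flavan‑3,4‑diols. No ring is closed in the product; the five‑membered osmate ring is transient and is cleaved again. C3 and C4 are both set by the existing C2 stereocentre: the allylic phenyl group covers one face of the pyran half‑chair, so both oxygens arrive on the opposite face, placing O3 trans to phenyl (3S) and O4 cis to O3 (4S). The step needs diastereofacial selectivity, secured by that C2 phenyl group, and chemoselectivity for the only non‑aromatic alkene, which the benzyl ethers and arenes do not challenge. Only C3 has to be right for the target, because C4 becomes the ketone in the next step.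

Step 6
Reactants: 8 (2R,3S,4S)‑5,7‑bis(benzyloxy)‑2‑phenylchroman‑3,4‑diol
Product: 9 (2R,3R)‑5,7‑bis(benzyloxy)‑3‑hydroxy‑2‑phenylchroman‑4‑one
Conditions: DDQ (1.15 equiv), 1,4‑dioxane, rt, dark
Reagents that add atoms: none
Why: DDQ dehydrogenation of an electron‑rich benzylic alcohol: hydride abstraction occurs only from C4–H, whose cation is stabilised by the ortho and para oxygens of the A ring (O1, 5‑OBn, 7‑OBn), whereas the non‑benzylic C3 carbinol and the C2–H next to an unactivated phenyl are left alone and no glycol‑cleavage pathway is open; no stereocentre is formed and C2 and C3 are untouched under these non‑basic conditions.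

Step 7
Reactants: 9 (2R,3R)‑5,7‑bis(benzyloxy)‑3‑hydroxy‑2‑phenylchroman‑4‑one; 10 (S)‑2‑methylbutanoic acid
Product: 11 (2R,3R)‑5,7‑bis(benzyloxy)‑4‑oxo‑2‑phenylchroman‑3‑yl (2S)‑2‑methylbutanoate
Conditions: DCC (1.2 equiv), DMAP (0.1 equiv), CH2Cl2, 0 °C → rt
Reagents that add atoms: (S)‑2‑methylbutanoic acid, CC[C@H](C)C(=O)O
Why: Steglich esterification: the acid is activated as the O‑acylisourea/acylpyridinium and acylates the secondary 3‑hydroxyl; with only catalytic DMAP and no stoichiometric base neither the α‑stereocentre of the acid (no ketene pathway) nor the enolisable C3 of the flavanone should epimerise, and the trans 2,3‑arrangement is in any case the thermodynamically preferred one.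

Step 8
Reactants: 11 (2R,3R)‑5,7‑bis(benzyloxy)‑4‑oxo‑2‑phenylchroman‑3‑yl (2S)‑2‑methylbutanoate
Product: 12 (2R,3R)‑5,7‑dihydroxy‑4‑oxo‑2‑phenylchroman‑3‑yl (2S)‑2‑methylbutanoate (target)
Conditions: H2 (1 atm), 10% Pd/C, EtOAc, rt; stopped after uptake of 2 equiv H2
Reagents that add atoms: none
Why: Catalytic hydrogenolysis of the two aryl benzyl ethers over palladium: the primary O–CH2Ph bonds cleave much faster than the secondary ring C2–O bond, the ester and the aryl ketone are not reduced at 1 atm, and the freed 5‑hydroxyl hydrogen‑bonds to the C4 carbonyl; no stereocentre is affected.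

Compound list
1 | 5,7‑dihydroxycoumarin | O=C1C=Cc2c(O)cc(O)cc2O1 | starting material
2 | 5,7‑bis(benzyloxy)‑2H‑chromen‑2‑one | O=C1C=Cc2c(OCc3ccccc3)cc(OCc3ccccc3)cc2O1 | intermediate
3 | 5,7‑bis(benzyloxy)‑2H‑chromen‑2‑ol (racemic lactol) | OC1C=Cc2c(OCc3ccccc3)cc(OCc3ccccc3)cc2O1 | intermediate
4 | 5,7‑bis(benzyloxy)‑2‑ethoxy‑2H‑chromene (racemic acetal) | CCOC1C=Cc2c(OCc3ccccc3)cc(OCc3ccccc3)cc2O1 | intermediate
5 | phenylboronic acid | OB(O)c1ccccc1 | starting material
6 | (2S)‑5,7‑bis(benzyloxy)‑2‑phenyl‑2H‑chromene | C1=C[C@@H](c2ccccc2)Oc2cc(OCc3ccccc3)cc(OCc3ccccc3)c21 | intermediate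
7 | cyclic osmate(VI) ester bridging O3 and O4 of 8 (both oxygens anti to phenyl) | O1[C@H]2[C@@H](O[Os]1(=O)=O)c1c(OCc3ccccc3)cc(OCc3ccccc3)cc1O[C@@H]2c1ccccc1 | intermediate
8 | (2R,3S,4S)‑5,7‑bis(benzyloxy)‑2‑phenylchroman‑3,4‑diol (2,3‑trans‑3,4‑cis) | O[C@H]1[C@@H](O)c2c(OCc3ccccc3)cc(OCc3ccccc3)cc2O[C@@H]1c1ccccc1 | intermediate
9 | (2R,3R)‑5,7‑bis(benzyloxy)‑3‑hydroxy‑2‑phenylchroman‑4‑one | O[C@H]1C(=O)c2c(OCc3ccccc3)cc(OCc3ccccc3)cc2O[C@@H]1c1ccccc1 | intermediate
10 | (S)‑2‑methylbutanoic acid | CC[C@H](C)C(=O)O | starting material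
11 | (2R,3R)‑5,7‑bis(benzyloxy)‑4‑oxo‑2‑phenylchroman‑3‑yl (2S)‑2‑methylbutanoate | CC[C@H](C)C(=O)O[C@H]1C(=O)c2c(OCc3ccccc3)cc(OCc3ccccc3)cc2O[C@@H]1c1ccccc1 | intermediate
12 | (2R,3R)‑5,7‑dihydroxy‑4‑oxo‑2‑phenylchroman‑3‑yl (2S)‑2‑methylbutanoate | CC[C@H](C)C(=O)O[C@H]1C(=O)c2c(O)cc(O)cc2O[C@@H]1c1ccccc1 | target

Total step count: 8
Longest linear sequence: 8 steps (1 → 12); phenylboronic acid 5 and acid 10 enter as purchased materials.

Steps most likely to fail

Step 5. Osmium may attack both alkene faces if the C2 phenyl group shields its face insufficiently, or the diol may be lost through over‑oxidation.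

Step 4. Enantioselectivity may erode because the very easily ionised 5,7‑dialkoxy acetal can react through a ligand‑free or uncatalysed background addition; the Ni(0) catalyst may also be deactivated by air. The fallback sets out from 4 and replaces asymmetric catalysis by resolution. Coupling with 5 under achiral Ni(cod)2/PPh3 catalysis should give racemic 5,7‑bis(benzyloxy)‑2‑phenyl‑2H‑chromene F1. Preparative SFC on a polysaccharide chiral stationary phase then separates the enantiomers, and the (2S)‑enantiomer rejoins the route as 6.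

Step 6. Chemoselectivity may be lost through further dehydrogenation of the ketol to the flavonol, attack on the benzyl ethers, or acid‑induced ionisation at C4 by the hydroquinone by‑product. The fallback sets out from 8 and reverses the order of acylation and oxidation, so that steric rather than electronic differentiation of the two hydroxyls is used. Esterification with 10 (1.0 equiv, DCC, cat. DMAP, CH2Cl2, −20 °C) should favour the equatorial 3‑hydroxyl over the pseudo‑axial 4‑hydroxyl shielded by the peri 5‑benzyloxy group, giving (2R,3S,4S)‑5,7‑bis(benzyloxy)‑4‑hydroxy‑2‑phenylchroman‑3‑yl (2S)‑2‑methylbutanoate F2. The remaining C4 carbinol is then oxidised with Dess–Martin periodinane/NaHCO3, where no selectivity is needed, and the route is rejoined at 11.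

Further compounds
F1 | step 4 | racemic 5,7‑bis(benzyloxy)‑2‑phenyl‑2H‑chromene | C1=CC(c2ccccc2)Oc2cc(OCc3ccccc3)cc(OCc3ccccc3)c21
F2 | step 6 | (2R,3S,4S)‑5,7‑bis(benzyloxy)‑4‑hydroxy‑2‑phenylchroman‑3‑yl (2S)‑2‑methylbutanoate | CC[C@H](C)C(=O)O[C@H]1[C@@H](O)c2c(OCc3ccccc3)cc(OCc3ccccc3)cc2O[C@@H]1c1ccccc1
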